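Two first-order channels fed from two separate charges are an easy case. Substrate goes to target, other conformer goes to isomer of the product, and substrate and other conformer interconvert; if that exchange is slow, the starting ratio r of isomer to target is κ, the rate constant of the other conformer's channel over that of the substrate's (a selectivity factor), times the charge ratio of other conformer to substrate.

in all of them: substrate 0.10 M
- dawn: other conformer 0.025 M; run made earlier
- dusk: other conformer 0.038 M; run made earlier
- flask: other conformer 0.0500 M; time 2.5 h

| run | time / h | isomer of the product / % | target / % |
|---|---|---|---|
| dawn | 0.250 | 14.1 | 15.4 |
| dawn | 0.500 | 19.2 | 27.4 |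
| dawn | 1.33 | 24.1 | 47.4 |
| dawn | 3.00 | 25.9 | 56.9 |
| dusk | 0.417 | 23.6 | 21.8 |
| dusk | 1.00 | 28.9 | 38.0 |
| dusk | 2.00 | 31.7 | 48.9 |
| dusk | 3.00 | 31.5 | 51.6 |

(each reading ± 0.3 percentage points)

- percentages count the substrate that a species holds: one side product counts as two
- reactions considered so far: substrate + target -> side product; other conformer <-> third conformer; third conformer -> third product; substrate <-> other conformer; substrate -> target; other conformer -> isomer of the product

- ratio of isomer of the product to target at 40 s
- ratio of isomer of the product to target at 2.5 h
- which of isomer of the product and target there is more of at 2.5 h

In powers of ten, the logarithm of r is a sum: the charge ratio's logarithm plus L, the common logarithm of κ. Two chemists dispute this flask. The first holds this charge view and, treating each charge as emptying into its own product, reads κ from a first reading as the ratio of the logarithms of what remains of each charge, so that time cancels; this is my reckoning, and it gives 5.71 in the dawn run and 5.44 in the dusk run, whose geometric mean has the exponent L = 0.746, so r in the flask starts near 2.79. The second holds a pool view, in which fast exchange makes one pool feeding both products at a fixed ratio whatever the charge: isomer gained over target gained between the second and third readings is 0.245 in the dawn run and 0.257 in the dusk run, and the dawn value puts r 1.06 powers of ten below the start of the charge view. The forecast takes the charge side, “The runs show a fast burst of isomer from the charged other conformer”, but with constants that differ from mine: r is 3.3 at 40 s and 0.77 at 2.5 h, with target ahead.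

The flask gives 2.73 at 40 s, which the forecast exceeds by a factor 1.21, and 0.763 at 2.5 h, with target ahead.

    substrate + target → side product (k = 0.0450 /M/min)
    other conformer ⇌ third conformer (K = 4.60, k = 0.00170 /min)
    third conformer → third product (k = 0.00590 /min)
    substrate ⇌ other conformer (K = 0.210, k = 0.00240 /min)
    substrate → target (k = 0.0150 /min)
    other conformer → isomer of the product (k = 0.0840 /min)

The pool view has its region late: in the flask at 1.25 h, other conformer stands at 0.563% against 17.5% of substrate, a ratio of 0.0322, and at 2.50 h that ratio is 0.0315; the same sum, applied to the amounts at 1.25 h, gives a rate ratio of 0.179, less than the 0.245 read from the dawn run. With 0.025 M of substrate, the sum gives 11.1 at 40 s, and that neighbour flask gives 10.8.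

(Readings and results stem from a simulated flask from invented constants, and the scatter is random.)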